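**Strategy.** Ring C (the terminal orsellinic acid) is disconnected across C-1–C-6 and C-3–C-4 to benzyl acetoacetate and benzyl crotonate. One Michael–Claisen operation joins these two open-chain esters into benzyl 6-methyl-2,4-dioxocyclohexane-1-carboxylate, a dihydro form of ring C. The feature exploited is that ring C carries its acyl group on O-4 only, with O-2 free next to the C-1 carboxyl. In the dione, O-4 is the exposed end of a vinylogous acid, whereas O-2 is screened by the C-1 ester and becomes a phenol only on aromatisation. The ring A–ring B acid chloride is therefore attached at O-4 before dehydrogenation, and the benzyl groups are removed last.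

Key step: step 5

Remark: ring A (the trimethoxybenzoyl unit) carries a methyl group at C-6 that 2,4,5-trimethoxybenzoic acid lacks, so step 1 installs it; ring B is taken from 2,4-dihydroxy-6-methylbenzaldehyde (formyl as latent carboxyl) and its 2-OH is benzylated so that no free phenol sits beside the acid chloride; ring atoms are numbered from the carboxyl-bearing carbon (C-1).

**Step 1**
Reactants: 1 2,4,5-trimethoxybenzoic acid
Product: 3 2,4,5-trimethoxy-6-methylbenzoic acid, via lithium 6-lithio-2,4,5-trimethoxybenzoate 2 (not isolated)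
Conditions: s-BuLi (2.2 equiv), TMEDA (2.2 equiv), THF, −78 °C; MeI (excess), −78 °C → rt; aq. HCl
Reagents that add atoms: iodomethane, CI
Why: Directed ortho-metalation of an unprotected benzoic acid, in which the lithium carboxylate and the 5-methoxy group together guide s-BuLi/TMEDA to C-6 (the only free position beside the carboxylate), followed by C-methylation of the aryllithium with MeI.

**Step 2**
Reactants: 3 2,4,5-trimethoxy-6-methylbenzoic acid; 4 2,4-dihydroxy-6-methylbenzaldehyde
Product: 6 4-formyl-3-hydroxy-5-methylphenyl 2,4,5-trimethoxy-6-methylbenzoate, via 2,4,5-trimethoxy-6-methylbenzoyl chloride 5 (not isolated)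
Conditions: (COCl)2, DMF (cat.), CH2Cl2, 0 °C → rt, evaporate; then 4, Et3N, DMAP (cat.), THF/CH2Cl2, 0 °C → rt
Reagents that add atoms: none
Why: Acid chloride formation followed by DMAP-catalysed esterification of a phenol, in which the unhindered 4-OH (para to the formyl group) is acylated in preference to the 2-OH that is held in a hydrogen bond to the aldehyde.

**Step 3**
Reactants: 6 4-formyl-3-hydroxy-5-methylphenyl 2,4,5-trimethoxy-6-methylbenzoate
Product: 7 3-(benzyloxy)-4-formyl-5-methylphenyl 2,4,5-trimethoxy-6-methylbenzoate
Conditions: BnBr, K2CO3, DMF, rt → 45 °C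
Reagents that add atoms: benzyl bromide, BrCc1ccccc1
Why: Williamson etherification of the chelated 2-OH, during which the aryl ester should survive because its carbonyl is flanked by the 2-methoxy and 6-methyl groups of ring A and is shielded from carbonate and phenoxide.

**Step 4**
Reactants: 7 3-(benzyloxy)-4-formyl-5-methylphenyl 2,4,5-trimethoxy-6-methylbenzoate
Product: 8 2-(benzyloxy)-6-methyl-4-[(2,4,5-trimethoxy-6-methylbenzoyl)oxy]benzoic acid
Conditions: NaClO2, NaH2PO4, 2-methyl-2-butene (excess), t-BuOH/THF/H2O, 0 °C → rt
Reagents that add atoms: sodium chlorite, [Na+].[O-]Cl=O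
Why: Pinnick oxidation converts the hindered aryl aldehyde into the acid in a buffered medium that leaves the aryl ester and benzyl ether intact, while 2-methyl-2-butene traps HOCl so that the electron-rich ring A is not chlorinated.

**Step 5**
Reactants: 9 benzyl acetoacetate; 10 benzyl (E)-but-2-enoate
Product: 12 benzyl trans-6-methyl-2,4-dioxocyclohexane-1-carboxylate (racemic), via dibenzyl 2-acetyl-3-methylpentanedioate 11 (not isolated)
Conditions: BnONa (1.05 equiv), BnOH/toluene, 80 °C; then 1 M HCl, 0 °C
Reagents that add atoms: none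
Why: The sodium enolate of 9 adds through C-2 to the β-carbon of 10 (Michael addition, forming C-1–C-6 of the new ring) to give 11, and after proton transfer the enolate of the acetyl methyl group attacks the crotonate-derived ester carbonyl (Claisen condensation of Dieckmann type, forming C-3–C-4) with expulsion of benzyloxide. The closest known reaction is the alkoxide-mediated condensation of acetoacetic esters with crotonic esters that gives dihydroorsellinates. The ring closes in a 6-(enolendo)-exo-trig mode. C-6 is formed without facial bias and C-1 equilibrates through the β-keto ester enol, so the racemic trans isomer (ester and methyl both equatorial) should result under thermodynamic control; neither centre survives step 7. The selectivity needed is C-alkylation at C-2 of the acetoacetate followed by closure through its methyl group, and it is secured because every event before the last is reversible under alkoxide whereas deprotonation of the product to its stabilised 1,3-dione enolate is not; benzyloxide as base makes any ester exchange degenerate.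

**Step 6**
Reactants: 8 2-(benzyloxy)-6-methyl-4-[(2,4,5-trimethoxy-6-methylbenzoyl)oxy]benzoic acid; 12 benzyl trans-6-methyl-2,4-dioxocyclohexane-1-carboxylate (racemic)
Product: 14 benzyl trans-4-({2-(benzyloxy)-6-methyl-4-[(2,4,5-trimethoxy-6-methylbenzoyl)oxy]benzoyl}oxy)-6-methyl-2-oxocyclohex-3-ene-1-carboxylate (racemic), via two-ring acid chloride 13 (not isolated)
Conditions: (COCl)2, DMF (cat.), CH2Cl2, 0 °C → rt, evaporate; then 12, Et3N, CH2Cl2, 0 °C → rt
Reagents that add atoms: none
Why: O-Acylation of a cyclic 1,3-dione enolate by an aroyl chloride gives the enol ester; the enolate is ambident between O-2 and O-4, and O-4 should be chosen because O-2 is flanked by the C-1 ester and cannot be reached by the 2,6-disubstituted aroyl chloride, while the absence of DMAP or cyanide avoids O-to-C acyl migration and the C-1/C-6 centres are carried through unchanged.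

**Step 7**
Reactants: 14 benzyl trans-4-({2-(benzyloxy)-6-methyl-4-[(2,4,5-trimethoxy-6-methylbenzoyl)oxy]benzoyl}oxy)-6-methyl-2-oxocyclohex-3-ene-1-carboxylate (racemic)
Product: 15 benzyl 4-({2-(benzyloxy)-6-methyl-4-[(2,4,5-trimethoxy-6-methylbenzoyl)oxy]benzoyl}oxy)-2-hydroxy-6-methylbenzoate
Conditions: DDQ (1.2 equiv), 1,4-dioxane, 60–80 °C
Reagents that add atoms: none
Why: DDQ dehydrogenation, in which the β-keto ester of 14 enolises to a cyclohexa-1,3-dienol, DDQ abstracts hydride from C-6 and loss of a proton from C-5 gives the arene with O-2 emerging as the hydrogen-bonded phenol; both stereocentres are erased here.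

**Step 8**
Reactants: 15 benzyl 4-({2-(benzyloxy)-6-methyl-4-[(2,4,5-trimethoxy-6-methylbenzoyl)oxy]benzoyl}oxy)-2-hydroxy-6-methylbenzoate
Product: 16 2-hydroxy-4-({2-hydroxy-6-methyl-4-[(2,4,5-trimethoxy-6-methylbenzoyl)oxy]benzoyl}oxy)-6-methylbenzoic acid (target)
Conditions: H2 (1 atm), 10% Pd/C, EtOAc, rt
Reagents that add atoms: none
Why: Catalytic hydrogenolysis cleaves the benzyl ester of ring C and the benzyl ether of ring B in one operation, while the two aryl esters and the arenes are inert to H2 over Pd/C at room temperature.

**Compound list**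

1 | 2,4,5-trimethoxybenzoic acid | COc1cc(OC)c(C(=O)O)cc1OC | starting material
2 | lithium 6-lithio-2,4,5-trimethoxybenzoate | [Li]OC(=O)c1c([Li])c(OC)c(OC)cc1OC | intermediate
3 | 2,4,5-trimethoxy-6-methylbenzoic acid (3,4,6-trimethoxy-2-methylbenzoic acid) | COc1cc(OC)c(C(=O)O)c(C)c1OC | intermediate
4 | 2,4-dihydroxy-6-methylbenzaldehyde | Cc1cc(O)cc(O)c1C=O | starting material
5 | 2,4,5-trimethoxy-6-methylbenzoyl chloride | COc1cc(OC)c(C(=O)Cl)c(C)c1OC | intermediate
6 | 4-formyl-3-hydroxy-5-methylphenyl 2,4,5-trimethoxy-6-methylbenzoate | COc1cc(OC)c(C(=O)Oc2cc(C)c(C=O)c(O)c2)c(C)c1OC | intermediate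
7 | 3-(benzyloxy)-4-formyl-5-methylphenyl 2,4,5-trimethoxy-6-methylbenzoate | COc1cc(OC)c(C(=O)Oc2cc(C)c(C=O)c(OCc3ccccc3)c2)c(C)c1OC | intermediate
8 | 2-(benzyloxy)-6-methyl-4-[(2,4,5-trimethoxy-6-methylbenzoyl)oxy]benzoic acid | COc1cc(OC)c(C(=O)Oc2cc(C)c(C(=O)O)c(OCc3ccccc3)c2)c(C)c1OC | intermediate
9 | benzyl acetoacetate | CC(=O)CC(=O)OCc1ccccc1 | starting material
10 | benzyl (E)-but-2-enoate | C/C=C/C(=O)OCc1ccccc1 | starting material
11 | dibenzyl 2-acetyl-3-methylpentanedioate (mixture of diastereomers, configuration not defined) | CC(=O)C(C(C)CC(=O)OCc1ccccc1)C(=O)OCc1ccccc1 | intermediate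
12 | benzyl trans-6-methyl-2,4-dioxocyclohexane-1-carboxylate (racemic; the (1S,6R) enantiomer is drawn) | C[C@@H]1CC(=O)CC(=O)[C@H]1C(=O)OCc1ccccc1 | intermediate
13 | 2-(benzyloxy)-6-methyl-4-[(2,4,5-trimethoxy-6-methylbenzoyl)oxy]benzoyl chloride | COc1cc(OC)c(C(=O)Oc2cc(C)c(C(=O)Cl)c(OCc3ccccc3)c2)c(C)c1OC | intermediate
14 | benzyl trans-4-({2-(benzyloxy)-6-methyl-4-[(2,4,5-trimethoxy-6-methylbenzoyl)oxy]benzoyl}oxy)-6-methyl-2-oxocyclohex-3-ene-1-carboxylate (racemic; the (1S,6R) enantiomer is drawn) | C[C@@H]1CC(OC(=O)c2c(C)cc(OC(=O)c3c(C)c(OC)c(OC)cc3OC)cc2OCc4ccccc4)=CC(=O)[C@H]1C(=O)OCc5ccccc5 | intermediate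
15 | benzyl 4-({2-(benzyloxy)-6-methyl-4-[(2,4,5-trimethoxy-6-methylbenzoyl)oxy]benzoyl}oxy)-2-hydroxy-6-methylbenzoate | COc1cc(OC)c(C(=O)Oc2cc(C)c(C(=O)Oc3cc(C)c(C(=O)OCc4ccccc4)c(O)c3)c(OCc5ccccc5)c2)c(C)c1OC | intermediate
16 | 2-hydroxy-4-({2-hydroxy-6-methyl-4-[(2,4,5-trimethoxy-6-methylbenzoyl)oxy]benzoyl}oxy)-6-methylbenzoic acid (no stereocentres) | COc1cc(OC)c(C(=O)Oc2cc(C)c(C(=O)Oc3cc(C)c(C(=O)O)c(O)c3)c(O)c2)c(C)c1OC | target

**Step count and risk**

Total step count: 8. Longest linear sequence: 7 steps (steps 1, 2, 3, 4, 6, 7, 8, from 1 to 16); the key step 5 feeds in at step 6.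

The three steps most likely to fail:

Step 6 (enol O-acylation). What may go wrong: acylation of the ambident dione enolate at O-2 or at C-3 instead of O-4, slow reaction of the doubly ortho-substituted acid chloride, or hydrolytic loss of the vinylogous anhydride during work-up. The fallback inverts the order of acylation and aromatisation. It sets out from 12, which is brominated with Br2 (1 equiv) in DMF at 0 °C to benzyl 3-bromo-6-methyl-2,4-dioxocyclohexane-1-carboxylate F1, not isolated. On warming to about 60 °C this should lose HBr and give benzyl 2,4-dihydroxy-6-methylbenzoate F2. Phenol F2 is then acylated with acid chloride 13 (Et3N, DMAP cat., CH2Cl2, 0 °C), where the 4-OH reacts because the 2-OH is tied up in a hydrogen bond to the ester. This gives 15 directly, where the fallback returns to the route, so step 7 is bypassed as well.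

Step 7 (dehydrogenation). What may go wrong: sluggish hydride abstraction, addition of the enol to the quinone in place of dehydrogenation, or cleavage of the enol ester on prolonged heating. The fallback raises the oxidation level by selenium chemistry instead of a quinone. It sets out from 14, which is treated with PhSeCl and pyridine in CH2Cl2 at 0 °C. Selenenylation at C-1 of the β-keto ester, from the face opposite the C-6 methyl, should give benzyl 4-({2-(benzyloxy)-6-methyl-4-[(2,4,5-trimethoxy-6-methylbenzoyl)oxy]benzoyl}oxy)-6-methyl-2-oxo-1-(phenylselanyl)cyclohex-3-ene-1-carboxylate F3. Oxidation with H2O2 (or mCPBA) at 0 °C gives the corresponding selenoxide F4, which should undergo syn-elimination towards C-6–H at or below room temperature. The cross-conjugated dienone so formed is the keto tautomer of 15 and enolises at once; the fallback returns at 15.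

Step 1 (directed metalation). What may go wrong: competing deprotonation at C-3 between the 2- and 4-methoxy groups, addition of s-BuLi to the carboxylate or displacement of the 2-methoxy group, and a second, benzylic metalation–methylation of the new methyl group. The fallback cleaves the C–H bond by carboxylate-directed cyclopalladation instead of by a base. It sets out from 1 and uses Pd(OAc)2 (10 mol %), MeB(OH)2, benzoquinone, Ag2CO3 and K2HPO4 in t-BuOH at 100 °C. The palladacycle can form only at C-6, the single C–H ortho to the carboxylate, and transmetalation with reductive elimination should deliver 3, where the fallback returns. It makes no new compound (entry F0).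

**Further compounds**

F1 | step 6 | benzyl 3-bromo-6-methyl-2,4-dioxocyclohexane-1-carboxylate (racemic, 1,6-trans, C-3 not defined) | C[C@@H]1CC(=O)C(Br)C(=O)[C@H]1C(=O)OCc1ccccc1
F2 | step 6 | benzyl 2,4-dihydroxy-6-methylbenzoate | Cc1cc(O)cc(O)c1C(=O)OCc1ccccc1
F3 | step 7 | benzyl 4-({2-(benzyloxy)-6-methyl-4-[(2,4,5-trimethoxy-6-methylbenzoyl)oxy]benzoyl}oxy)-6-methyl-2-oxo-1-(phenylselanyl)cyclohex-3-ene-1-carboxylate (racemic, selenium trans to the C-6 methyl) | C[C@@H]1CC(OC(=O)c2c(C)cc(OC(=O)c3c(C)c(OC)c(OC)cc3OC)cc2OCc4ccccc4)=CC(=O)[C@]1([Se]c5ccccc5)C(=O)OCc6ccccc6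
F4 | step 7 | benzyl 4-({2-(benzyloxy)-6-methyl-4-[(2,4,5-trimethoxy-6-methylbenzoyl)oxy]benzoyl}oxy)-6-methyl-2-oxo-1-(phenylseleninyl)cyclohex-3-ene-1-carboxylate (racemic, selenium trans to the C-6 methyl, configuration at selenium not defined) | C[C@@H]1CC(OC(=O)c2c(C)cc(OC(=O)c3c(C)c(OC)c(OC)cc3OC)cc2OCc4ccccc4)=CC(=O)[C@]1([Se](=O)c5ccccc5)C(=O)OCc6ccccc6
F0 | step 1 | none | none
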